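**Retrosynthetic overview**

- The strategy rests on one feature of unit 1 (the 7-methoxyflavanone): its C4 ketone is bonded to C4a of ring A, a carbon ortho to C8a–O1 and to C5–O and para to C7–OMe. The pyranone ring can therefore be closed by acylating a 3,5-dioxygenated phenyl ether ortho to its ether oxygen, after O1–C2 and the C2 stereocentre are already in place.
- Target 20 comes from protected biflavanone 19 by one Lewis-acid deprotection (three benzyl ethers and the peri 5-methyl ether of unit 1).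
- 19 comes from acid 17 by C4–C4a closure; 17 gets its O1–C2 bond by Mitsunobu inversion of the (R)-β-hydroxy ester 14, itself from asymmetric hydrogenation of β-keto ester 13.
- Unit 2 is built the same way from the aldehyde of diaryl ether 3 (SNAr of 1 on 2); the carboxyl carbon of ring B of unit 1 travels as a methyl ester and is homologated to 13 only after unit 2 is closed.
- Ring order: pyranone of unit 2 (step 6), then pyranone of unit 1 (step 11).

Key step: step 11

Assumption: 1 and 6 are taken as catalogue compounds; SEGPHOS is 5,5′-bis(diphenylphosphino)-4,4′-bi-1,3-benzodioxole, and the ring B carboxyl is carried as an ester because that carbon needs a mask stable to base and Lewis acid while unit 2 is built.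

**Route**

Step 1
Reactants: 1 methyl 4-(benzyloxy)-3-hydroxybenzoate; 2 4-fluorobenzaldehyde
Product: 3 methyl 4-(benzyloxy)-3-(4-formylphenoxy)benzoate
Conditions: K2CO3, DMF, 100 °C
Reagents that add atoms: none
Why: Nucleophilic aromatic substitution (SNAr): the phenoxide of 1 adds para to the formyl group of 2 and fluoride leaves from the Meisenheimer adduct, while the methyl ester and benzyl ether are inert to anhydrous carbonate.

Step 2
Reactants: 3 methyl 4-(benzyloxy)-3-(4-formylphenoxy)benzoate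
Product: 4 methyl 4-(benzyloxy)-3-[4-(3-ethoxy-3-oxopropanoyl)phenoxy]benzoate
Conditions: N2CHCO2Et, SnCl2 (cat.), CH2Cl2, rt
Reagents that add atoms: ethyl diazoacetate, CCOC(=O)C=[N+]=[N-]
Why: Roskamp homologation: the diazo carbon adds to the Lewis-acid-activated aldehyde and a 1,2-hydride shift with loss of N2 should give the β-keto ester, the aryl ester not reacting.

Step 3
Reactants: 4 methyl 4-(benzyloxy)-3-[4-(3-ethoxy-3-oxopropanoyl)phenoxy]benzoate
Product: 5 methyl 4-(benzyloxy)-3-{4-[(1R)-3-ethoxy-1-hydroxy-3-oxopropyl]phenoxy}benzoate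
Conditions: H2 (30 bar), [RuCl(p-cymene)((S)-SEGPHOS)]Cl (1 mol %), EtOH, 60 °C
Reagents that add atoms: none
Why: Noyori asymmetric hydrogenation of a β-keto ester: chelation of the keto ester to the Ru–diphosphine hydride fixes the face, and the (S)-ligand (the hand that gives (S)-3-hydroxybutanoate from acetoacetate, the descriptor changing because aryl outranks CH2CO2Et) should give the (R)-carbinol, with benzyl ethers and the aryl ester untouched by this homogeneous catalyst.

Step 4
Reactants: 5 methyl 4-(benzyloxy)-3-{4-[(1R)-3-ethoxy-1-hydroxy-3-oxopropyl]phenoxy}benzoate; 6 3,5-bis(benzyloxy)phenol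
Product: 7 methyl 4-(benzyloxy)-3-{4-[(1S)-1-[3,5-bis(benzyloxy)phenoxy]-3-ethoxy-3-oxopropyl]phenoxy}benzoate
Conditions: PPh3, DIAD, toluene, 0 °C to rt
Reagents that add atoms: none
Why: Mitsunobu etherification: the phenoxide of 6 displaces the alkoxyphosphonium group by SN2 with inversion, turning the (R)-carbinol into the (S)-aryl ether, and the non-polar cold medium disfavours ionisation and elimination to the cinnamate.

Step 5
Reactants: 7 methyl 4-(benzyloxy)-3-{4-[(1S)-1-[3,5-bis(benzyloxy)phenoxy]-3-ethoxy-3-oxopropyl]phenoxy}benzoate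
Product: 8 4-(benzyloxy)-3-{4-[(1S)-1-[3,5-bis(benzyloxy)phenoxy]-2-carboxyethyl]phenoxy}benzoic acid
Conditions: LiOH·H2O, THF/MeOH/H2O, rt then 45 °C; then 1 M HCl
Reagents that add atoms: lithium hydroxide, [Li+].[OH-]
Why: Saponification of both esters: the aliphatic ester goes first at room temperature and its carboxylate then resists E1cB loss of the aryloxide while the benzoate is cleaved on warming, and no base-sensitive stereocentre is present yet.

Step 6
Reactants: 8 4-(benzyloxy)-3-{4-[(1S)-1-[3,5-bis(benzyloxy)phenoxy]-2-carboxyethyl]phenoxy}benzoic acid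
Product: 11 4-(benzyloxy)-3-{4-[(2S)-5,7-bis(benzyloxy)-4-oxochroman-2-yl]phenoxy}benzoic acid, via bis(trifluoroacetic) mixed anhydride 9 (not isolated), via cyclised aroyl trifluoroacetate 10 (not isolated)
Conditions: (CF3CO)2O, CH2Cl2 (0.02 M), 0 °C; then aq. NaHCO3/THF; then citric acid
Reagents that add atoms: none
Why: Intramolecular Friedel–Crafts acylation: the aliphatic mixed anhydride acylates the symmetric 3,5-bis(benzyloxy)phenoxy ring ortho to the ether oxygen in a 6-exo-trig closure without touching the C2–O bond, and the aroyl trifluoroacetate, which has no arene within reach (the aryloxy group is meta to it), is hydrolysed back to the acid on work-up.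

Step 7
Reactants: 11 4-(benzyloxy)-3-{4-[(2S)-5,7-bis(benzyloxy)-4-oxochroman-2-yl]phenoxy}benzoic acid
Product: 13 methyl 3-{4-(benzyloxy)-3-[4-((2S)-5,7-bis(benzyloxy)-4-oxochroman-2-yl)phenoxy]phenyl}-3-oxopropanoate, via acyl imidazolide 12 (not isolated)
Conditions: CDI, THF, rt; then Mg(O2CCH2CO2Me)2, THF, 45 °C; then cold 1 M HCl
Reagents that add atoms: magnesium bis(methyl malonate), COC(=O)CC(=O)[O-].COC(=O)CC(=O)[O-].[Mg+2]
Why: Masamune–Brooks malonate homologation: the acyl imidazolide C-acylates the magnesium enolate of the malonate half ester and decarboxylation gives the β-keto ester under near-neutral conditions that should not enolise the flavanone of unit 2.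

Step 8
Reactants: 13 methyl 3-{4-(benzyloxy)-3-[4-((2S)-5,7-bis(benzyloxy)-4-oxochroman-2-yl)phenoxy]phenyl}-3-oxopropanoate
Product: 14 methyl (3R)-3-{4-(benzyloxy)-3-[4-((2S)-5,7-bis(benzyloxy)-4-oxochroman-2-yl)phenoxy]phenyl}-3-hydroxypropanoate
Conditions: H2 (30 bar), [RuCl(p-cymene)((S)-SEGPHOS)]Cl (2 mol %), MeOH/CH2Cl2, 50 °C
Reagents that add atoms: none
Why: Noyori asymmetric hydrogenation as in step 3: only the chelating β-keto ester is a substrate for the diamine-free Ru–diphosphine halide catalyst, so the chromanone ketone of unit 2 should survive, and the (S)-ligand should again set the (R)-carbinol.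

Step 9
Reactants: 14 methyl (3R)-3-{4-(benzyloxy)-3-[4-((2S)-5,7-bis(benzyloxy)-4-oxochroman-2-yl)phenoxy]phenyl}-3-hydroxypropanoate; 15 3,5-dimethoxyphenol
Product: 16 methyl (3S)-3-{4-(benzyloxy)-3-[4-((2S)-5,7-bis(benzyloxy)-4-oxochroman-2-yl)phenoxy]phenyl}-3-(3,5-dimethoxyphenoxy)propanoate
Conditions: PPh3, DIAD, toluene, −10 °C to rt
Reagents that add atoms: none
Why: Mitsunobu etherification with SN2 inversion as in step 4, setting the (S)-ether that becomes C2 of unit 1; the ester and the meta-aryloxy group inductively offset the para-benzyloxy donor so substitution should outrun ionisation, and nothing basic enough to open the unit 2 flavanone is present.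

Step 10
Reactants: 16 methyl (3S)-3-{4-(benzyloxy)-3-[4-((2S)-5,7-bis(benzyloxy)-4-oxochroman-2-yl)phenoxy]phenyl}-3-(3,5-dimethoxyphenoxy)propanoate
Product: 17 (3S)-3-{4-(benzyloxy)-3-[4-((2S)-5,7-bis(benzyloxy)-4-oxochroman-2-yl)phenoxy]phenyl}-3-(3,5-dimethoxyphenoxy)propanoic acid
Conditions: Me3SnOH, ClCH2CH2Cl, 70 °C; then 0.5 M HCl wash
Reagents that add atoms: trimethyltin hydroxide, C[Sn](C)(C)O
Why: Trimethyltin hydroxide ester cleavage (Nicolaou conditions): tin-assisted hydroxide transfer cleaves the methyl ester under essentially neutral conditions, avoiding the hydroxide-induced retro-oxa-Michael opening and racemisation of the unit 2 flavanone and E1cB loss of the aryloxide.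

Step 11
Reactants: 17 (3S)-3-{4-(benzyloxy)-3-[4-((2S)-5,7-bis(benzyloxy)-4-oxochroman-2-yl)phenoxy]phenyl}-3-(3,5-dimethoxyphenoxy)propanoic acid
Product: 19 (2S)-2-{4-(benzyloxy)-3-[4-((2S)-5,7-bis(benzyloxy)-4-oxochroman-2-yl)phenoxy]phenyl}-5,7-dimethoxychroman-4-one, via trifluoroacetic mixed anhydride 18 (not isolated)
Conditions: (CF3CO)2O (2.5 equiv), CH2Cl2 (0.02 M), −10 to 0 °C; then aq. NaHCO3
Reagents that add atoms: none
Why: Trifluoroacetic anhydride turns the acid into mixed anhydride 18, which, helped by the trifluoroacetic acid it liberates, acts as an acylium equivalent; the carbon of the 3,5-dimethoxyphenoxy ring ortho to the ether oxygen attacks it and loss of a proton from the arenium ion gives the aryl ketone, forming C4–C4a. This is an intramolecular Friedel–Crafts acylation of the kind that converts 3-aryloxypropanoic acids into chroman-4-ones. The pyranone ring of unit 1 closes in a 6-exo-trig mode at the acyl carbon. No stereocentre is created, and C2, set in step 9, should keep its (S) configuration because no bond to it is made or broken. The step needs regiocontrol, chemoselectivity and an intact benzylic C2–O1 bond: the two ortho positions of the symmetric ring are equivalent and the para position cannot be reached, the 1,3,5-trioxygenated ring is far more nucleophilic than ring B of unit 1 (five-ring indanone closure) or the ketone-deactivated ring A of unit 2, and that nucleophilicity allows a cold, dilute, short reaction in which the β-acyl group and the meta-aryloxy substituent hold back ionisation of the para-benzyloxybenzylic ether.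

Step 12
Reactants: 19 (2S)-2-{4-(benzyloxy)-3-[4-((2S)-5,7-bis(benzyloxy)-4-oxochroman-2-yl)phenoxy]phenyl}-5,7-dimethoxychroman-4-one
Product: 20 7-O-methyltetrahydroochnaflavone, (2S)-2-{3-[4-((2S)-5,7-dihydroxy-4-oxochroman-2-yl)phenoxy]-4-hydroxyphenyl}-5-hydroxy-7-methoxychroman-4-one
Conditions: BCl3, C6HMe5, CH2Cl2, −78 to 0 °C; then MeOH, H2O
Reagents that add atoms: none
Why: Lewis-acid ether cleavage: BCl3 removes the three benzyl ethers in the cold with pentamethylbenzene trapping the benzyl cations, and on warming the boron chelated to the C4 carbonyl of unit 1 should remove only the peri 5-methyl ether (chelation-assisted demethylation), the 7-methyl ether having no such assistance.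

**Compound list**

1 | methyl 4-(benzyloxy)-3-hydroxybenzoate | COC(=O)c1ccc(OCc2ccccc2)c(O)c1 | starting material
2 | 4-fluorobenzaldehyde | O=Cc1ccc(F)cc1 | starting material
3 | methyl 4-(benzyloxy)-3-(4-formylphenoxy)benzoate | COC(=O)c1ccc(OCc2ccccc2)c(Oc2ccc(C=O)cc2)c1 | intermediate
4 | methyl 4-(benzyloxy)-3-[4-(3-ethoxy-3-oxopropanoyl)phenoxy]benzoate | COC(=O)c1ccc(OCc2ccccc2)c(Oc2ccc(C(=O)CC(=O)OCC)cc2)c1 | intermediate
5 | methyl 4-(benzyloxy)-3-{4-[(1R)-3-ethoxy-1-hydroxy-3-oxopropyl]phenoxy}benzoate | COC(=O)c1ccc(OCc2ccccc2)c(Oc2ccc([C@H](O)CC(=O)OCC)cc2)c1 | intermediate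
6 | 3,5-bis(benzyloxy)phenol | Oc1cc(OCc2ccccc2)cc(OCc2ccccc2)c1 | starting material
7 | methyl 4-(benzyloxy)-3-{4-[(1S)-1-[3,5-bis(benzyloxy)phenoxy]-3-ethoxy-3-oxopropyl]phenoxy}benzoate | COC(=O)c1ccc(OCc2ccccc2)c(Oc2ccc([C@@H](Oc3cc(OCc4ccccc4)cc(OCc4ccccc4)c3)CC(=O)OCC)cc2)c1 | intermediate
8 | 4-(benzyloxy)-3-{4-[(1S)-1-[3,5-bis(benzyloxy)phenoxy]-2-carboxyethyl]phenoxy}benzoic acid | OC(=O)c1ccc(OCc2ccccc2)c(Oc2ccc([C@@H](Oc3cc(OCc4ccccc4)cc(OCc4ccccc4)c3)CC(=O)O)cc2)c1 | intermediate
9 | bis(trifluoroacetic) mixed anhydride of diacid 8 | O=C(OC(=O)C(F)(F)F)c1ccc(OCc2ccccc2)c(Oc2ccc([C@@H](Oc3cc(OCc4ccccc4)cc(OCc4ccccc4)c3)CC(=O)OC(=O)C(F)(F)F)cc2)c1 | intermediate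
10 | aroyl trifluoroacetate of flavanone acid 11 | O=C(OC(=O)C(F)(F)F)c1ccc(OCc2ccccc2)c(Oc2ccc([C@@H]3CC(=O)c4c(OCc5ccccc5)cc(OCc5ccccc5)cc4O3)cc2)c1 | intermediate
11 | 4-(benzyloxy)-3-{4-[(2S)-5,7-bis(benzyloxy)-4-oxochroman-2-yl]phenoxy}benzoic acid | OC(=O)c1ccc(OCc2ccccc2)c(Oc2ccc([C@@H]3CC(=O)c4c(OCc5ccccc5)cc(OCc5ccccc5)cc4O3)cc2)c1 | intermediate
12 | acyl imidazolide of acid 11 | O=C(n1ccnc1)c1ccc(OCc2ccccc2)c(Oc2ccc([C@@H]3CC(=O)c4c(OCc5ccccc5)cc(OCc5ccccc5)cc4O3)cc2)c1 | intermediate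
13 | methyl 3-{4-(benzyloxy)-3-[4-((2S)-5,7-bis(benzyloxy)-4-oxochroman-2-yl)phenoxy]phenyl}-3-oxopropanoate | COC(=O)CC(=O)c1ccc(OCc2ccccc2)c(Oc2ccc([C@@H]3CC(=O)c4c(OCc5ccccc5)cc(OCc5ccccc5)cc4O3)cc2)c1 | intermediate
14 | methyl (3R)-3-{4-(benzyloxy)-3-[4-((2S)-5,7-bis(benzyloxy)-4-oxochroman-2-yl)phenoxy]phenyl}-3-hydroxypropanoate | COC(=O)C[C@@H](O)c1ccc(OCc2ccccc2)c(Oc2ccc([C@@H]3CC(=O)c4c(OCc5ccccc5)cc(OCc5ccccc5)cc4O3)cc2)c1 | intermediate
15 | 3,5-dimethoxyphenol | COc1cc(O)cc(OC)c1 | starting material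
16 | methyl (3S)-3-{4-(benzyloxy)-3-[4-((2S)-5,7-bis(benzyloxy)-4-oxochroman-2-yl)phenoxy]phenyl}-3-(3,5-dimethoxyphenoxy)propanoate | COC(=O)C[C@H](Oc1cc(OC)cc(OC)c1)c1ccc(OCc2ccccc2)c(Oc2ccc([C@@H]3CC(=O)c4c(OCc5ccccc5)cc(OCc5ccccc5)cc4O3)cc2)c1 | intermediate
17 | (3S)-3-{4-(benzyloxy)-3-[4-((2S)-5,7-bis(benzyloxy)-4-oxochroman-2-yl)phenoxy]phenyl}-3-(3,5-dimethoxyphenoxy)propanoic acid | OC(=O)C[C@H](Oc1cc(OC)cc(OC)c1)c1ccc(OCc2ccccc2)c(Oc2ccc([C@@H]3CC(=O)c4c(OCc5ccccc5)cc(OCc5ccccc5)cc4O3)cc2)c1 | intermediate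
18 | trifluoroacetic mixed anhydride of acid 17 | O=C(OC(=O)C(F)(F)F)C[C@H](Oc1cc(OC)cc(OC)c1)c1ccc(OCc2ccccc2)c(Oc2ccc([C@@H]3CC(=O)c4c(OCc5ccccc5)cc(OCc5ccccc5)cc4O3)cc2)c1 | intermediate
19 | (2S)-2-{4-(benzyloxy)-3-[4-((2S)-5,7-bis(benzyloxy)-4-oxochroman-2-yl)phenoxy]phenyl}-5,7-dimethoxychroman-4-one | COc1cc(OC)c2c(c1)O[C@H](c1ccc(OCc3ccccc3)c(Oc3ccc([C@@H]4CC(=O)c5c(OCc6ccccc6)cc(OCc6ccccc6)cc5O4)cc3)c1)CC2=O | intermediate
20 | 7-O-methyltetrahydroochnaflavone | COc1cc(O)c2c(c1)O[C@H](c1ccc(O)c(Oc3ccc([C@@H]4CC(=O)c5c(O)cc(O)cc5O4)cc3)c1)CC2=O | target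

**Step count and risks**

Total step count: 12. Longest linear sequence: 12 steps (from 1 or 2 to 20).

Steps most likely to fail:

1. Step 11 (key ring closure). What may go wrong: acid-induced heterolysis of the benzylic O1–C2 bond of unit 1, before or after closure, with loss of the phenol or of configuration at C2, and competing C-trifluoroacetylation of the electron-rich ring. Fallback: set out from acid 17 and make the acid chloride F1 with 1-chloro-N,N,2-trimethylprop-1-en-1-amine in CH2Cl2 at 0 °C (neutral). The acid chloride F1 is then closed without any protic acid as its acyl triflate, using AgOTf and 2,6-di-tert-butyl-4-methylpyridine in CH2Cl2 at −40 °C, which comes back to the route at 19.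

2. Step 9 (Mitsunobu on the unit 1 carbinol). What may go wrong: anti-elimination of the alkoxyphosphonium intermediate to the cinnamate through the acidic C–H next to the ester, and partial ionisation at the para-benzyloxy-substituted benzylic carbon that erodes the inversion. Fallback: set out from acid 11 and replace the β-hydroxy ester by a carbinol with no acidic neighbouring C–H.
   - Chemoselective reduction of the acid with BH3·SMe2 (THF, 0 °C) should give the benzylic alcohol F2, and MnO2 in CH2Cl2 the aldehyde F3.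
   - A Re-face-selective asymmetric allylboration should give the (R)-homoallylic alcohol F4; allylB(pin) would be used with the enantiomer of the 3,3′-bis(2,4,6-triisopropylphenyl)-BINOL phosphoric acid that gives (R)-1-phenylbut-3-en-1-ol from benzaldehyde, the ketone of unit 2 being inert.
   - Mitsunobu etherification with 15 (PPh3, DIAD, toluene) should give the (S)-homoallyl aryl ether F5.
   - Lemieux–Johnson cleavage (OsO4 cat., NaIO4, 2,6-lutidine, dioxane/H2O) should give the aldehyde F6, which is oxidised at once (NaClO2, NaH2PO4, 2-methyl-2-butene, t-BuOH/H2O) to come back to the route at 17.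

3. Step 12 (global deprotection). What may go wrong: Lewis-acid-induced opening of a pyranone ring at C2–O1 with epimerisation through the chalcone, C-benzylation of the freed phloroglucinol ring by benzyl cations, or incomplete removal of the peri methyl ether. Fallback: set out from 19 and remove the three benzyl ethers by neutral hydrogenolysis (H2, palladium on carbon, EtOAc/THF) to give the triphenol F7. The triphenol F7 then needs only the chelation-assisted demethylation of the single peri methyl ether (BCl3, CH2Cl2, −78 to 0 °C), with no benzyl cations present, which comes back to the route at 20.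

**Further compounds**

F1 | step 11 | (3S)-3-{4-(benzyloxy)-3-[4-((2S)-5,7-bis(benzyloxy)-4-oxochroman-2-yl)phenoxy]phenyl}-3-(3,5-dimethoxyphenoxy)propanoyl chloride | O=C(Cl)C[C@H](Oc1cc(OC)cc(OC)c1)c1ccc(OCc2ccccc2)c(Oc2ccc([C@@H]3CC(=O)c4c(OCc5ccccc5)cc(OCc5ccccc5)cc4O3)cc2)c1
F2 | step 9 | (2S)-5,7-bis(benzyloxy)-2-{4-[2-(benzyloxy)-5-(hydroxymethyl)phenoxy]phenyl}chroman-4-one | OCc1ccc(OCc2ccccc2)c(Oc2ccc([C@@H]3CC(=O)c4c(OCc5ccccc5)cc(OCc5ccccc5)cc4O3)cc2)c1
F3 | step 9 | 4-(benzyloxy)-3-{4-[(2S)-5,7-bis(benzyloxy)-4-oxochroman-2-yl]phenoxy}benzaldehyde | O=Cc1ccc(OCc2ccccc2)c(Oc2ccc([C@@H]3CC(=O)c4c(OCc5ccccc5)cc(OCc5ccccc5)cc4O3)cc2)c1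
F4 | step 9 | (2S)-5,7-bis(benzyloxy)-2-{4-[2-(benzyloxy)-5-((1R)-1-hydroxybut-3-en-1-yl)phenoxy]phenyl}chroman-4-one | C=CC[C@@H](O)c1ccc(OCc2ccccc2)c(Oc2ccc([C@@H]3CC(=O)c4c(OCc5ccccc5)cc(OCc5ccccc5)cc4O3)cc2)c1
F5 | step 9 | (2S)-5,7-bis(benzyloxy)-2-{4-[2-(benzyloxy)-5-((1S)-1-(3,5-dimethoxyphenoxy)but-3-en-1-yl)phenoxy]phenyl}chroman-4-one | C=CC[C@H](Oc1cc(OC)cc(OC)c1)c1ccc(OCc2ccccc2)c(Oc2ccc([C@@H]3CC(=O)c4c(OCc5ccccc5)cc(OCc5ccccc5)cc4O3)cc2)c1
F6 | step 9 | (3S)-3-{4-(benzyloxy)-3-[4-((2S)-5,7-bis(benzyloxy)-4-oxochroman-2-yl)phenoxy]phenyl}-3-(3,5-dimethoxyphenoxy)propanal | O=CC[C@H](Oc1cc(OC)cc(OC)c1)c1ccc(OCc2ccccc2)c(Oc2ccc([C@@H]3CC(=O)c4c(OCc5ccccc5)cc(OCc5ccccc5)cc4O3)cc2)c1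
F7 | step 12 | (2S)-2-{3-[4-((2S)-5,7-dihydroxy-4-oxochroman-2-yl)phenoxy]-4-hydroxyphenyl}-5,7-dimethoxychroman-4-one | COc1cc(OC)c2c(c1)O[C@H](c1ccc(O)c(Oc3ccc([C@@H]4CC(=O)c5c(O)cc(O)cc5O4)cc3)c1)CC2=O
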